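**Retrosynthetic overview** (disconnections listed in the order the bonds are made)
1. Ring A is bought intact as 2,4,6-trihydroxybenzaldehyde 1; its formyl carbon is the future ketone carbon and steers all ring-A regiochemistry until the last step.
2. C8–CH2 bond: cut to prenyl bromide 2 (C-prenylation of 1 gives aldehyde 3).
3. Pyran ring (O1–C2 and C4–C4a): cut to prenal 4, through ortho-quinone methide 5 and oxa-6π closure, giving chromene aldehyde 6.
4. Key disconnection, made last: the ketone C(=O)–aryl bond to the 4-hydroxyphenyl ring. The formyl carbon of 6 is used with reversed polarity as an acyl anion (aroylpalladium from its C–H bond) and joined to the electrophilic ipso carbon of 4-iodophenol 7, giving vismiaphenone E 8.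
5. Ring order: ring A (purchased), then the pyran ring (step 2), then the ready-made 4-hydroxyphenyl ring attached (step 3).

Assumption: the target has no stereocentre (its only stereo element is the ring-locked cis chromene alkene), so "single enantiomer" is read as the single constitution drawn.

**Step 1**
Reactants: 1 2,4,6-trihydroxybenzaldehyde; 2 prenyl bromide (1-bromo-3-methylbut-2-ene)
Product: 3 2,4,6-trihydroxy-3-(3-methylbut-2-en-1-yl)benzaldehyde
Conditions: 2 (0.9 equiv), KOH (10% aq., 2 equiv), 0 °C → rt; then 1 M HCl
Reagents that add atoms: none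
Why: C-alkylation of an ambident phloroglucinol phenoxide (aqueous-base C-prenylation), in which water solvates the phenoxide oxygens so the ring carbon attacks the allylic bromide by SN2, the two free ring carbons of 1 are equivalent so only one mono-C-prenyl isomer can form, a deficit of 2 limits double alkylation, and no stereocentre is formed.

**Step 2**
Reactants: 3 2,4,6-trihydroxy-3-(3-methylbut-2-en-1-yl)benzaldehyde; 4 3-methylbut-2-enal (prenal)
Product: 6 5,7-dihydroxy-2,2-dimethyl-8-(3-methylbut-2-en-1-yl)-2H-chromene-6-carbaldehyde, via ortho-quinone methide 5 (not isolated)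
Conditions: 4 (1.5 equiv), Ca(OH)2 (2 equiv), MeOH, rt; then 1 M HCl
Reagents that add atoms: none
Why: Formal [3+3] chromene annulation (aldol-type C-addition and dehydration, then oxa-6π electrocyclisation), in which the only free ring carbon of the phenoxide adds to the aldehyde of 4, water is lost through the most acidic, non-chelated para oxygen to give ortho-quinone methide 5, and ring closure is expected to place the pyran oxygen para to the formyl group; the new ring alkene is necessarily cis and no stereocentre is formed.

**Step 3**
Reactants: 6 5,7-dihydroxy-2,2-dimethyl-8-(3-methylbut-2-en-1-yl)-2H-chromene-6-carbaldehyde; 7 4-iodophenol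
Product: 8 vismiaphenone E, [5,7-dihydroxy-2,2-dimethyl-8-(3-methylbut-2-en-1-yl)-2H-chromen-6-yl](4-hydroxyphenyl)methanone
Conditions: 7 (2 equiv), PdCl2 (5 mol %), LiCl (20 mol %), Na2CO3 (3 equiv), DMF, 100 °C, N2; then 1 M HCl
Reagents that add atoms: none
Why: Phenoxide-directed palladium-catalysed formyl C–H arylation of a salicylaldehyde with an aryl iodide, in which zerovalent palladium (formed in situ from PdCl2) inserts into the C–I bond of 7, the arylpalladium binds an ortho phenoxide of 6, the neighbouring formyl C–H is cleaved to an aroyl(aryl)palladium so that the normally electrophilic carbonyl carbon acts as the acyl anion partner, and reductive elimination forms the diaryl ketone; ring A has no other C–H bond to arylate and no stereocentre is formed.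

**Compound list**
1 | 2,4,6-trihydroxybenzaldehyde | O=Cc1c(O)cc(O)cc1O | starting material
2 | prenyl bromide (1-bromo-3-methylbut-2-ene) | CC(C)=CCBr | starting material
3 | 2,4,6-trihydroxy-3-(3-methylbut-2-en-1-yl)benzaldehyde | CC(C)=CCc1c(O)cc(O)c(C=O)c1O | intermediate
4 | 3-methylbut-2-enal (prenal) | CC(C)=CC=O | starting material
5 | ortho-quinone methide, (3Z)-2,6-dihydroxy-5-(3-methylbut-2-en-1-yl)-3-(3-methylbut-2-en-1-ylidene)-4-oxocyclohexa-1,5-diene-1-carbaldehyde | O=CC1=C(O)/C(=C/C=C(C)C)C(=O)C(CC=C(C)C)=C1O | intermediate (not isolated)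
6 | 5,7-dihydroxy-2,2-dimethyl-8-(3-methylbut-2-en-1-yl)-2H-chromene-6-carbaldehyde | CC(C)=CCc1c(O)c(C=O)c(O)c2c1OC(C)(C)C=C2 | intermediate
7 | 4-iodophenol | Oc1ccc(I)cc1 | starting material
8 | vismiaphenone E, [5,7-dihydroxy-2,2-dimethyl-8-(3-methylbut-2-en-1-yl)-2H-chromen-6-yl](4-hydroxyphenyl)methanone (achiral) | CC(C)=CCc1c(O)c(C(=O)c2ccc(O)cc2)c(O)c2c1OC(C)(C)C=C2 | target

**Total step count:** 3
**Longest linear sequence:** 3 steps (1 → 3 → 6 → 8)

**Steps most likely to fail, with fallbacks**

Step 3 (highest risk). The aroylpalladium is flanked by two oxygen substituents and may lose CO. The arylpalladium phenoxide could instead add across the neighbouring prenyl alkene (oxypalladation to a second pyran ring) or give a Heck product on the chromene alkene. Unprotected 4-iodophenol may also slow the catalyst. The fallback sets out from 6 and comes back at 8, and keeps the formyl carbon as an acyl anion in an explicit, protected form. Both phenols are protected (MOMCl, iPr2NEt, CH2Cl2, 0 °C → rt) to give 5,7-bis(methoxymethoxy)-2,2-dimethyl-8-(3-methylbut-2-en-1-yl)-2H-chromene-6-carbaldehyde F1. Condensation with tert-butylhydrazine hydrochloride (NaOAc, EtOH, 60 °C) gives 5,7-bis(methoxymethoxy)-2,2-dimethyl-8-(3-methylbut-2-en-1-yl)-2H-chromene-6-carbaldehyde (E)-N-tert-butylhydrazone F2, an aza-enolate acyl anion equivalent. Palladium-catalysed C-arylation with 1-bromo-4-(methoxymethoxy)benzene (Pd2(dba)3, DPEphos, NaOtBu, toluene, 80 °C), followed by tautomerisation of the first-formed azo compound, gives [5,7-bis(methoxymethoxy)-2,2-dimethyl-8-(3-methylbut-2-en-1-yl)-2H-chromen-6-yl][4-(methoxymethoxy)phenyl]methanone N-tert-butylhydrazone F3. Treatment with 3 M HCl in MeOH/THF at 40 °C hydrolyses the hydrazone and all three MOM ethers to give 8.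

Step 2. Ring closure through an ortho oxygen instead of the para oxygen would give the 8-formyl-6-prenyl regioisomer, which would have to be separated; the ratio is not certain in advance. The fallback sets out from 3 and comes back at 6, and fixes the pyran oxygen before the ring is made. Selective O-alkylation of the non-chelated, most acidic 4-hydroxyl with 3-chloro-3-methylbut-1-yne (CuCl2 (1 mol %), DBU, MeCN, 0 °C) gives 2,6-dihydroxy-3-(3-methylbut-2-en-1-yl)-4-[(2-methylbut-3-yn-2-yl)oxy]benzaldehyde F4. Heating in xylene at 140 °C triggers propargyl Claisen rearrangement to the only free ortho carbon, enolisation, 1,5-hydrogen shift and oxa-6π closure, which can only give 6.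

Step 1. Double C-prenylation, geminal dialkylation and O-prenylation compete with the wanted mono-C-alkylation, so the yield is expected to be modest. The fallback sets out from 1 and comes back at 6, and reverses the order of the first two events. The Ca(OH)2/MeOH annulation is run on 1 with 1.0 equiv of 4 to give 5,7-dihydroxy-2,2-dimethyl-2H-chromene-6-carbaldehyde F5, which has a single free ring carbon. C-prenylation of that carbon with 2 (KOH, 10% aq., 0 °C) cannot over-alkylate on carbon and gives 6.

**Further compounds**
F1 | step 3 | 5,7-bis(methoxymethoxy)-2,2-dimethyl-8-(3-methylbut-2-en-1-yl)-2H-chromene-6-carbaldehyde | CC(C)=CCc1c(OCOC)c(C=O)c(OCOC)c2c1OC(C)(C)C=C2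
F2 | step 3 | 5,7-bis(methoxymethoxy)-2,2-dimethyl-8-(3-methylbut-2-en-1-yl)-2H-chromene-6-carbaldehyde (E)-N-tert-butylhydrazone | CC(C)=CCc1c(OCOC)c(/C=N/NC(C)(C)C)c(OCOC)c2c1OC(C)(C)C=C2
F3 | step 3 | [5,7-bis(methoxymethoxy)-2,2-dimethyl-8-(3-methylbut-2-en-1-yl)-2H-chromen-6-yl][4-(methoxymethoxy)phenyl]methanone N-tert-butylhydrazone (C=N geometry not fixed) | CC(C)=CCc1c(OCOC)c(C(=NNC(C)(C)C)c3ccc(OCOC)cc3)c(OCOC)c2c1OC(C)(C)C=C2
F4 | step 2 | 2,6-dihydroxy-3-(3-methylbut-2-en-1-yl)-4-[(2-methylbut-3-yn-2-yl)oxy]benzaldehyde | CC(C)=CCc1c(O)c(C=O)c(O)cc1OC(C)(C)C#C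
F5 | step 1 | 5,7-dihydroxy-2,2-dimethyl-2H-chromene-6-carbaldehyde | O=Cc1c(O)cc2OC(C)(C)C=Cc2c1O
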